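**Plan**

1. Target numbering (6-oxabicyclo[3.2.2]non-3-ene-2,7-dione): C1 is the CH between the two C=O groups, C2 the ketone, C3 carries the allyl group, then C4, C5 the ketal carbon, O6, C7 the lactone C=O, C8 carries the aryl group, C9 the methyl group.
2. Retrosynthesis: open the methyl ketal and lactone at C5, remove C7 from C1 (carboxylation retron), then remove the C9 methyl (enolate alkylation retron). This leaves 2-allyl-6-arylcyclohept-2-ene-1,4-dione.
3. Enabling feature: the carbocycle C1-C2-C3-C4-C5-C9-C8 is a masked cyclohept-2-ene-1,4-dione in which C9 is alpha to C5=O. A transannular aldol bond C2–C9 folds it into a 1-hydroxybicyclo[3.2.0]hept-2-en-4-one. In that form C2–C3 and C5–C9 are the two bonds of a [3+2] annulation between a cyclobutanone (C2, C1, C8, C9) and a beta-acylvinyl anion equivalent (C5, C4, C3).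
4. Forward order: the cyclobutane comes first ([2+2]) and the cyclopentene second (key step). Retro-aldol cleavage of the temporary C2–C9 bond merges both into the seven-membered ring, followed by methyl, carboxyl and the lactone bridge.
5. Helpers: SiMe2tBu (Brook trigger), SPh (anion stabiliser, later the leaving group that installs C3=C4), and the temporary four-membered ring.
6. Stereochemistry: C8 comes from enantioselective deprotonation of the prochiral cyclobutanone, C9 from methylation anti to the aryl group, and C1 and C5 from equilibrating closure of the lactol bridge.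

Key step: step 8

Assumption 1: one enantiomer of the amide is taken to give the S enol silane 5, by analogy with other 3-arylcyclobutanones.
Assumption 2: the C1-epimeric keto acids can give two bridged lactols. The one with the aryl group on the side of the two-atom lactone bridge (target series) is taken as the more stable, because the other places the aryl group beside the allyl-bearing three-atom bridge. The two interconvert through the open keto acid.

Step 1
Reactants: 1 3,4,5-trimethoxybenzaldehyde
Product: 2 3,4,5-trimethoxystyrene (5-ethenyl-1,2,3-trimethoxybenzene)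
Conditions: Ph3PCH3Br, KOtBu, THF, 0 °C to rt
Reagents that add atoms: methyltriphenylphosphonium bromide C[P+](c1ccccc1)(c1ccccc1)c1ccccc1.[Br-]
Why: Wittig methylenation of an aromatic aldehyde is routine, touches nothing else and forms no stereocentre.

Step 2
Reactants: 2 3,4,5-trimethoxystyrene
Product: 3 rac-2,2-dichloro-3-(3,4,5-trimethoxyphenyl)cyclobutan-1-one
Conditions: Cl3CCOCl, Zn-Cu couple, Et2O, reflux
Reagents that add atoms: trichloroacetyl chloride ClC(=O)C(Cl)(Cl)Cl
Why: In this ketene-alkene [2+2] cycloaddition, dichloroketene bonds through its carbonyl carbon to the CH2 terminus of the electron-rich styrene and gives the 3-aryl regioisomer, whose single racemic stereocentre ceases to be one in step 3.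

Step 3
Reactants: 3 rac-2,2-dichloro-3-(3,4,5-trimethoxyphenyl)cyclobutan-1-one
Product: 4 3-(3,4,5-trimethoxyphenyl)cyclobutan-1-one (achiral, mirror-symmetric)
Conditions: Zn dust, AcOH, rt to 60 °C
Reagents that add atoms: none
Why: Reductive dechlorination of an alpha,alpha-dichloroketone by zinc through the zinc enolate leaves the prochiral cyclobutanone and does not affect the aryl ethers.

Step 4
Reactants: 4 3-(3,4,5-trimethoxyphenyl)cyclobutan-1-one
Product: 5 (S)-trimethyl{[3-(3,4,5-trimethoxyphenyl)cyclobut-1-en-1-yl]oxy}silane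
Conditions: C2-symmetric bis(1-phenylethyl)amine (its enantiomer chosen for the S enol silane), n-BuLi, THF; Me3SiCl, then 4, -100 °C
Reagents that add atoms: chlorotrimethylsilane C[Si](C)(C)Cl
Why: Enantioselective deprotonation by a C2-symmetric chiral lithium amide with in situ silyl trapping, a desymmetrisation established for 3-arylcyclobutanones, distinguishes the two enantiotopic CH2 groups and so fixes the aryl-bearing carbon as S.

Step 5
Reactants: 6 tert-butyl(dimethyl)(prop-2-yn-1-yloxy)silane; 7 allyl bromide
Product: 9 rac-1-[tert-butyl(dimethyl)silyl]hex-5-en-2-yn-1-ol, via dilithio alkoxide 8 (not isolated)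
Conditions: n-BuLi then t-BuLi, THF, -78 to -45 °C; CuI (10 mol %), 7, -45 to 0 °C; aq NH4Cl
Reagents that add atoms: none
Why: Double lithiation, retro-Brook (O-to-C) silyl migration and copper-catalysed allylation of the acetylide terminus give the alpha-silyl propargylic alcohol, whose racemic carbinol centre is removed in step 6.

Step 6
Reactants: 9 rac-1-[tert-butyl(dimethyl)silyl]hex-5-en-2-yn-1-ol
Product: 10 1-[tert-butyl(dimethyl)silyl]hex-5-en-2-yn-1-one
Conditions: Dess-Martin periodinane, CH2Cl2, 0 °C
Reagents that add atoms: none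
Why: Dess-Martin oxidation under neutral conditions turns the alpha-silyl carbinol into the acylsilane without Brook rearrangement or isomerisation of the skipped enyne.

Step 7
Reactants: 10 1-[tert-butyl(dimethyl)silyl]hex-5-en-2-yn-1-one; 11 benzenethiol
Product: 12 (Z)-1-[tert-butyl(dimethyl)silyl]-3-(phenylsulfanyl)hexa-2,5-dien-1-one
Conditions: Et3N (5 mol %), CH2Cl2, -20 °C
Reagents that add atoms: none
Why: Thia-Michael addition to the alkynoylsilane proceeds by anti addition and should give mainly the Z isomer, a geometry that does not matter later because it is lost in the allyl anion.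

Step 8
Reactants: 5 (S)-trimethyl{[3-(3,4,5-trimethoxyphenyl)cyclobut-1-en-1-yl]oxy}silane; 12 (Z)-1-[tert-butyl(dimethyl)silyl]-3-(phenylsulfanyl)hexa-2,5-dien-1-one
Product: 15 (1R,5R,6S)-4-{[tert-butyl(dimethyl)silyl]oxy}-2-(phenylsulfanyl)-2-(prop-2-en-1-yl)-6-(3,4,5-trimethoxyphenyl)bicyclo[3.2.0]hept-3-en-1-ol (C2 epimers), via lithium enolate 13 (not isolated), via Brook allyllithium 14 (not isolated)
Conditions: 5, MeLi, THF, 0 °C; then 12, -80 to -30 °C; AcOH quench
Reagents that add atoms: none
Why: Proposed new method: the enolate carbon of 13 adds 1,2 to the acylsilane carbonyl of 12 (first bond, C5–C9 of the target), the alpha-silyl alkoxide undergoes Brook rearrangement, and the sulfur-stabilised allyl anion 14 attacks the regenerated, strain-activated cyclobutanone carbonyl through its gamma-carbon (second bond, C2–C3 of the target). The closest known reaction type is the Brook-rearrangement-mediated [3+2] annulation of beta-(phenylsulfanyl)acryloylsilanes with lithium enolates of methyl ketones, which gives 4-silyloxycyclopent-3-enols; new here are a cyclobutanone enolate as the two-carbon partner and a fully substituted beta-carbon. The only ring closed is the cyclopentene, by a 5-exo-trig aldol-type attack of the carbanion on C=O, and the four-membered ring allows only cis fusion. In the numbering of 15, C5 is set by approach anti to the C6 aryl group, C1 follows from the cis fusion and C2 is uncontrolled, which is harmless because all three are erased or reset in step 9 and only C6 is carried on. The step needs 1,2- over 1,4-addition and gamma- over alpha-attack of the allyl anion: the beta-carbon of 12 is fully substituted and deactivated by the sulfur donor, and alpha-attack would give a strained cyclopropanolate that forms reversibly. Proton transfer from the alpha-hydrogens to 14 is the competing path and should be held back by the low temperature and the short five-membered transition state.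

Step 9
Reactants: 15 (1R,5R,6S)-4-{[tert-butyl(dimethyl)silyl]oxy}-2-(phenylsulfanyl)-2-(prop-2-en-1-yl)-6-(3,4,5-trimethoxyphenyl)bicyclo[3.2.0]hept-3-en-1-ol
Product: 18 (5R,6S)-5-methyl-2-(prop-2-en-1-yl)-6-(3,4,5-trimethoxyphenyl)cyclohept-2-ene-1,4-dione, via bicyclic enone alkoxide 16 (not isolated), via cycloheptenedione enolate 17 (not isolated)
Conditions: KN(SiMe3)2, THF, -78 °C; Bu4N[Ph3SiF2], MeI, -78 to 0 °C
Reagents that add atoms: iodomethane CI
Why: Fluoride unmasks the ketone, thiophenolate leaves by E1cB elimination, the strained beta-alkoxy ketone undergoes de Mayo-type retro-aldol cleavage of the ring-fusion bond, and the regiodefined enolate 17 is methylated anti to the aryl group, which sets C5 trans to C6.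

Step 10
Reactants: 18 (5R,6S)-5-methyl-2-(prop-2-en-1-yl)-6-(3,4,5-trimethoxyphenyl)cyclohept-2-ene-1,4-dione
Product: 20 (1R,5S,8R,9R)-5-hydroxy-9-methyl-3-(prop-2-en-1-yl)-8-(3,4,5-trimethoxyphenyl)-6-oxabicyclo[3.2.2]non-3-ene-2,7-dione, via lithium keto carboxylate 19 (not isolated)
Conditions: LiN(SiMe3)2, THF, -78 °C; CO2 (gas); 1 M HCl, 0 °C
Reagents that add atoms: carbon dioxide O=C=O
Why: Kinetic alpha'-deprotonation at the only CH2 next to a carbonyl group and carboxylation of that enolate give a beta-keto acid whose acidic carbon epimerises until the carboxyl group adds to the electrophilic enedione carbonyl (lactol formation), which sets C1 and C5 together under thermodynamic control and shields the acid from decarboxylation because the required enol would be a bridgehead alkene.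

Step 11
Reactants: 20 (1R,5S,8R,9R)-5-hydroxy-9-methyl-3-(prop-2-en-1-yl)-8-(3,4,5-trimethoxyphenyl)-6-oxabicyclo[3.2.2]non-3-ene-2,7-dione
Product: 21 (1R,5S,8R,9R)-5-methoxy-9-methyl-3-(prop-2-en-1-yl)-8-(3,4,5-trimethoxyphenyl)-6-oxabicyclo[3.2.2]non-3-ene-2,7-dione (target)
Conditions: MeOH, pyridinium p-toluenesulfonate (cat.), 4 Å molecular sieves, rt
Reagents that add atoms: methanol CO
Why: Pseudo-ester formation of a keto acid (acid-catalysed exchange of the lactol hydroxyl for methoxyl) should outrun Fischer esterification because the methyl hemiketal is trapped intramolecularly by the carboxyl group, and the bridge allows only S at C5 once C1 is R.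

**Compound list**

1 | 3,4,5-trimethoxybenzaldehyde | COc1cc(C=O)cc(OC)c1OC | starting material
2 | 3,4,5-trimethoxystyrene | C=Cc1cc(OC)c(OC)c(OC)c1 | intermediate
3 | rac-2,2-dichloro-3-(3,4,5-trimethoxyphenyl)cyclobutan-1-one | O=C1CC(c2cc(OC)c(OC)c(OC)c2)C1(Cl)Cl | intermediate
4 | 3-(3,4,5-trimethoxyphenyl)cyclobutan-1-one | O=C1CC(c2cc(OC)c(OC)c(OC)c2)C1 | intermediate
5 | (S)-trimethyl{[3-(3,4,5-trimethoxyphenyl)cyclobut-1-en-1-yl]oxy}silane | C1[C@H](c2cc(OC)c(OC)c(OC)c2)C=C1O[Si](C)(C)C | intermediate
6 | tert-butyl(dimethyl)(prop-2-yn-1-yloxy)silane | C#CCO[Si](C)(C)C(C)(C)C | starting material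
7 | allyl bromide | C=CCBr | starting material
8 | lithium 1-[tert-butyl(dimethyl)silyl]-3-lithioprop-2-yn-1-olate | [Li]C#CC(O[Li])[Si](C)(C)C(C)(C)C | intermediate
9 | rac-1-[tert-butyl(dimethyl)silyl]hex-5-en-2-yn-1-ol | C=CCC#CC(O)[Si](C)(C)C(C)(C)C | intermediate
10 | 1-[tert-butyl(dimethyl)silyl]hex-5-en-2-yn-1-one | C=CCC#CC(=O)[Si](C)(C)C(C)(C)C | intermediate
11 | benzenethiol | Sc1ccccc1 | starting material
12 | (Z)-1-[tert-butyl(dimethyl)silyl]-3-(phenylsulfanyl)hexa-2,5-dien-1-one | C=CC/C(Sc1ccccc1)=C/C(=O)[Si](C)(C)C(C)(C)C | intermediate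
13 | lithium (S)-3-(3,4,5-trimethoxyphenyl)cyclobut-1-en-1-olate | C1[C@H](c2cc(OC)c(OC)c(OC)c2)C=C1O[Li] | intermediate
14 | trans-2-[1-(silyloxy)-3-lithio-3-(phenylsulfanyl)hexa-1,5-dien-1-yl]-3-arylcyclobutanone (allyllithium after 1,2-addition and Brook shift) | C1[C@H](c2cc(OC)c(OC)c(OC)c2)[C@@H](C(O[Si](C)(C)C(C)(C)C)=CC([Li])(CC=C)Sc2ccccc2)C1=O | intermediate
15 | (1R,5R,6S)-4-{[tert-butyl(dimethyl)silyl]oxy}-2-(phenylsulfanyl)-2-(prop-2-en-1-yl)-6-(3,4,5-trimethoxyphenyl)bicyclo[3.2.0]hept-3-en-1-ol, cis-fused, five-membered ring anti to aryl, C2 epimers | C1[C@H](c3cc(OC)c(OC)c(OC)c3)[C@H]2C(O[Si](C)(C)C(C)(C)C)=CC(CC=C)(Sc3ccccc3)[C@@]12O | intermediate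
16 | potassium (1R,5R,6S)-4-oxo-2-(prop-2-en-1-yl)-6-(3,4,5-trimethoxyphenyl)bicyclo[3.2.0]hept-2-en-1-olate | C1[C@H](c3cc(OC)c(OC)c(OC)c3)[C@H]2C(=O)C=C(CC=C)[C@@]12[O-].[K+] | intermediate
17 | potassium C4–C5 enolate of 2-allyl-6-(3,4,5-trimethoxyphenyl)cyclohept-2-ene-1,4-dione | C=CCC1=CC([O-])=C[C@@H](c2cc(OC)c(OC)c(OC)c2)CC1=O.[K+] | intermediate
18 | (5R,6S)-5-methyl-2-(prop-2-en-1-yl)-6-(3,4,5-trimethoxyphenyl)cyclohept-2-ene-1,4-dione | C=CCC1=CC(=O)[C@H](C)[C@@H](c2cc(OC)c(OC)c(OC)c2)CC1=O | intermediate
19 | lithium 3-allyl-6-methyl-2,5-dioxo-7-(3,4,5-trimethoxyphenyl)cyclohept-3-ene-1-carboxylate (carboxyl-bearing carbon labile) | C=CCC1=CC(=O)[C@H](C)[C@@H](c2cc(OC)c(OC)c(OC)c2)C(C(=O)[O-])C1=O.[Li+] | intermediate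
20 | (1R,5S,8R,9R)-5-hydroxy-9-methyl-3-(prop-2-en-1-yl)-8-(3,4,5-trimethoxyphenyl)-6-oxabicyclo[3.2.2]non-3-ene-2,7-dione | C=CCC1=C[C@@]2(O)OC(=O)[C@@H](C1=O)[C@H](c1cc(OC)c(OC)c(OC)c1)[C@H]2C | intermediate
21 | (1R,5S,8R,9R)-5-methoxy-9-methyl-3-(prop-2-en-1-yl)-8-(3,4,5-trimethoxyphenyl)-6-oxabicyclo[3.2.2]non-3-ene-2,7-dione | C=CCC1=C[C@@]2(OC)OC(=O)[C@@H](C1=O)[C@H](c1cc(OC)c(OC)c(OC)c1)[C@H]2C | target

Total step count: 11. Longest linear sequence: 8 (steps 1 to 4 and 8 to 11).

**Steps most likely to fail**

Step 8. The hindered 1,2-addition may revert, or the allyl anion may be quenched by proton transfer before the ring closes.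
- The fallback makes the two bonds one after the other with known chemistry. It sets out from 5 (through enolate 13) and comes back at 18, so it also replaces step 9.
- Pent-1-en-4-yne is carboxylated (EtMgBr, CO2) to hex-5-en-2-ynoic acid F1. This is hydroiodinated (NaI, AcOH) to (Z)-3-iodohexa-2,5-dienoic acid F2 and converted with oxalyl chloride into (Z)-3-iodohexa-2,5-dienoyl chloride F3.
- Enolate 13 is C-acylated with F3 to 2-[(Z)-3-iodohexa-2,5-dienoyl]-3-arylcyclobutanone F4.
- F4 is a 1,3-diketone and is methylated between its carbonyl groups (K2CO3, MeI) to the 2-methyl-2-acylcyclobutanone F5.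
- Bu3SnH and AIBN then generate the vinyl radical, which adds to the cyclobutanone carbonyl. The alkoxy radical cleaves the ring bond to the methyl-bearing carbon (Dowd-Beckwith three-atom ring expansion).
- Hydrogen transfer, followed by base equilibration to the trans isomer, gives 18.

Step 9. Proton exchange among the enolates may scramble the site of methylation, methylation may occur on oxygen, or thiolate may add back to the enedione.
- The fallback methylates before the ring is opened, where only one site can enolise. It sets out from 15 and comes back at 18.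
- The tertiary alcohol is silylated (Et3SiOTf, 2,6-lutidine) to the triethylsilyl ether F6.
- The enol silane alone is cleaved and thiophenol eliminated (Bu4NF/AcOH at low temperature, then DBU) to the bicyclic enone silyl ether F7.
- LiN(iPr)2 and MeI alkylate the ring-fusion carbon, the only alpha'-position, to the ring-fusion methyl enone F8.
- Bu4NF then frees the alkoxide. Retro-aldol cleavage and protonation under equilibrating conditions give 18.

Step 10. Deprotonation may occur at the doubly allylic CH2, CO2 may be lost before the lactol closes, or the bridge may close to the wrong diastereomer.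
- The fallback installs the ketal first and closes the bridge under aprotic acid. It sets out from 18 and comes back at 21, so it also replaces step 11.
- The C4 carbonyl is converted (CH(OMe)3, TsOH, MeOH, regioisomer separated) into the 4,4-dimethoxy enone F9, which has a single enolisable position.
- LiN(SiMe3)2 and CO2 give the dimethoxy keto acid F10.
- Camphorsulfonic acid in CH2Cl2 over 5 Å molecular sieves ionises the ketal. The carboxyl group traps the oxocarbenium ion with loss of methanol and gives 21.

**Further compounds**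

F1 | step 8 | hex-5-en-2-ynoic acid | C=CCC#CC(=O)O
F2 | step 8 | (Z)-3-iodohexa-2,5-dienoic acid | C=CC/C(I)=C/C(=O)O
F3 | step 8 | (Z)-3-iodohexa-2,5-dienoyl chloride | C=CC/C(I)=C/C(=O)Cl
F4 | step 8 | 2-[(Z)-3-iodohexa-2,5-dienoyl]-3-(3,4,5-trimethoxyphenyl)cyclobutan-1-one, aryl-bearing carbon as in 5, C2 labile | C1[C@H](c2cc(OC)c(OC)c(OC)c2)C(C(=O)/C=C(I)/CC=C)C1=O
F5 | step 8 | 2-[(Z)-3-iodohexa-2,5-dienoyl]-2-methyl-3-(3,4,5-trimethoxyphenyl)cyclobutan-1-one, aryl-bearing carbon as in 5, C2 inconsequential | C1[C@H](c2cc(OC)c(OC)c(OC)c2)C(C)(C(=O)/C=C(I)/CC=C)C1=O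
F6 | step 9 | triethylsilyl ether of 15 | C1[C@H](c3cc(OC)c(OC)c(OC)c3)[C@H]2C(O[Si](C)(C)C(C)(C)C)=CC(CC=C)(Sc3ccccc3)[C@@]12O[Si](CC)(CC)CC
F7 | step 9 | cis-fused 2-allyl-1-(triethylsilyloxy)-6-(3,4,5-trimethoxyphenyl)bicyclo[3.2.0]hept-2-en-4-one | C1[C@H](c3cc(OC)c(OC)c(OC)c3)[C@H]2C(=O)C=C(CC=C)[C@@]12O[Si](CC)(CC)CC
F8 | step 9 | 5-methyl derivative of F7 (methyl at the ring-fusion carbon, cis fusion kept) | C1[C@H](c3cc(OC)c(OC)c(OC)c3)[C@@]2(C)C(=O)C=C(CC=C)[C@@]12O[Si](CC)(CC)CC
F9 | step 10 | (5R,6S)-4,4-dimethoxy-5-methyl-2-(prop-2-en-1-yl)-6-(3,4,5-trimethoxyphenyl)cyclohept-2-en-1-one | C=CCC1=CC(OC)(OC)[C@H](C)[C@@H](c2cc(OC)c(OC)c(OC)c2)CC1=O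
F10 | step 10 | 3-allyl-5,5-dimethoxy-6-methyl-2-oxo-7-(3,4,5-trimethoxyphenyl)cyclohept-3-ene-1-carboxylic acid (carboxyl-bearing carbon labile) | C=CCC1=CC(OC)(OC)[C@H](C)[C@@H](c2cc(OC)c(OC)c(OC)c2)C(C(=O)O)C1=O
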